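**Retrosynthetic overview**
1. Target 31 ⇐ tetrabenzyl ether 30 (hydrogenolysis) ⇐ bis-lactone 28 by double enolate hydroxylation, which sets both tertiary carbinol centres last.
2. 28 ⇐ 24 by removing both dithianes (desulfurisation) and both menthyl acetals (NaBH4/KOH, then relactonisation).
3. Key disconnection in 24 (lactone A): Michael addition of lithiated dithiane 21 to chiral butenolide 4 makes the C4–C bond, and the enolate is benzylated in the same pot by bromide 19.
4. 19 ⇐ the same Michael addition–benzylation on 4 with biaryl dithiane 12 and bromide 14 (lactone B).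
5. 12 ⇐ Suzuki coupling of two 5-bromovanillin-derived arenes (7 + 11). Ring order: furanone ring (step 1), biaryl, lactone B, lactone A; both lactones are reopened and reclosed in step 16.

Assumption: 5-bromovanillin, O-benzylvanillin, 4-(benzyloxy)-3-methoxybenzyl alcohol, (+)-menthol and the racemic Davis oxaziridine are bought.

Abbreviations: Bn = benzyl; TIPS = tri(propan-2-yl)silyl; Men = (1S,2R,5S)-5-methyl-2-(propan-2-yl)cyclohexyl, the (+)-menthyl group. "The biaryl" = 2,2'-bis(benzyloxy)-3,3'-dimethoxybiphenyl, substituted at C5 (ring X) and C5' (ring Y).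

**Route**

Step 1
Reactants: 1 furfural
Product: 2 5-hydroxyfuran-2(5H)-one (racemic)
Conditions: O2, visible light, rose bengal (C20H2Cl4I4Na2O5, 0.5 mol %), MeOH, 20 °C
Reagents that add atoms: dioxygen O=O
Why: Singlet-oxygen [4+2] cycloaddition to the furan and methanolysis of the endoperoxide (photooxygenation) expel the formyl carbon as methyl formate and leave the γ-hydroxybutenolide.

Step 2
Reactants: 2 5-hydroxyfuran-2(5H)-one; 3 (+)-menthol
Product: 4 (5S)-5-(Men-oxy)furan-2(5H)-one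
Conditions: p-TsOH·H2O (cat.), toluene, reflux, Dean–Stark; crystallise from hexane, re-equilibrate the mother liquor with acid and recrystallise
Reagents that add atoms: none
Why: Acid-catalysed acetalisation gives both C5 epimers, which interconvert under acid while only the (5S) epimer crystallises, so crystallisation-driven epimerisation delivers one diastereomer (C5 = S).

Step 3
Reactants: 5 5-bromovanillin
Product: 6 4-(benzyloxy)-3-bromo-5-methoxybenzaldehyde
Conditions: BnBr, K2CO3, DMF, 60 °C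
Reagents that add atoms: benzyl bromide BrCc1ccccc1
Why: Williamson etherification of the phenoxide, needed because all later organolithium and enolate steps require a masked phenol.

Step 4
Reactants: 6 4-(benzyloxy)-3-bromo-5-methoxybenzaldehyde
Product: 7 2-[4-(benzyloxy)-3-bromo-5-methoxyphenyl]-1,3-dithiane
Conditions: propane-1,3-dithiol (1.1 equiv), BF3·OEt2 (0.3 equiv), CH2Cl2, 0 °C → rt
Reagents that add atoms: propane-1,3-dithiol SCCCS
Why: Lewis-acid thioacetalisation turns the aldehyde into the acyl-anion equivalent that will later serve as the Michael donor.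

Step 5
Reactants: 6 4-(benzyloxy)-3-bromo-5-methoxybenzaldehyde
Product: 8 [4-(benzyloxy)-3-bromo-5-methoxyphenyl]methanol
Conditions: NaBH4, MeOH/THF, 0 °C
Reagents that add atoms: none
Why: Borohydride reduction of the aldehyde leaves the aryl bromide and benzyl ether untouched.

Step 6
Reactants: 8 [4-(benzyloxy)-3-bromo-5-methoxyphenyl]methanol
Product: 9 {[4-(benzyloxy)-3-bromo-5-methoxyphenyl]methoxy}tri(propan-2-yl)silane
Conditions: TIPSCl, imidazole, DMF, rt
Reagents that add atoms: chlorotri(propan-2-yl)silane CC(C)[Si](Cl)(C(C)C)C(C)C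
Why: Silylation gives a benzylic ether that survives n-BuLi, aqueous K3PO4 and the dithiane anion.

Step 7
Reactants: 9 {[4-(benzyloxy)-3-bromo-5-methoxyphenyl]methoxy}tri(propan-2-yl)silane
Product: 11 2-[2-(benzyloxy)-3-methoxy-5-(TIPS-oxymethyl)phenyl]-4,4,5,5-tetramethyl-1,3,2-dioxaborolane, via aryllithium 10 (not isolated)
Conditions: n-BuLi, THF, −78 °C; 2-isopropoxy-4,4,5,5-tetramethyl-1,3,2-dioxaborolane, −78 °C → rt; H2O
Reagents that add atoms: 2-isopropoxy-4,4,5,5-tetramethyl-1,3,2-dioxaborolane CC(C)OB1OC(C)(C)C(C)(C)O1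
Why: Bromine–lithium exchange is fast at −78 °C and the aryllithium is trapped by the boron electrophile (lithiation–borylation) before it can attack the neighbouring benzyl ether.

Step 8
Reactants: 7 2-[4-(benzyloxy)-3-bromo-5-methoxyphenyl]-1,3-dithiane; 11 the aryl pinacol boronate
Product: 12 the biaryl carrying 1,3-dithian-2-yl at C5 (ring X) and CH2OTIPS at C5' (ring Y)
Conditions: Pd(OAc)2 (3 mol %), 2-dicyclohexylphosphino-2',6'-dimethoxybiphenyl (SPhos, 6 mol %), K3PO4, toluene/H2O 10:1, 90 °C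
Reagents that add atoms: none
Why: Suzuki–Miyaura coupling with a bulky electron-rich phosphine joins the two ortho-alkoxy arenes, and the choice of halide and boronate fixes which ring carries the dithiane and which the CH2O group.

Step 9
Reactants: 13 [4-(benzyloxy)-3-methoxyphenyl]methanol
Product: 14 1-(benzyloxy)-4-(bromomethyl)-2-methoxybenzene
Conditions: PBr3 (0.4 equiv), Et2O, 0 °C; used at once
Reagents that add atoms: phosphorus tribromide BrP(Br)Br
Why: Bromide displaces the phosphite ester of the electron-rich benzylic alcohol (SN2 bromination).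

Step 10
Reactants: 12 biaryl dithiane; 4 (5S)-5-(Men-oxy)furan-2(5H)-one; 14 1-(benzyloxy)-4-(bromomethyl)-2-methoxybenzene
Product: 17 (3S,4S,5S)-3-[4-(benzyloxy)-3-methoxybenzyl]-4-{2-[5'-(TIPS-oxymethyl)biaryl-5-yl]-1,3-dithian-2-yl}-5-(Men-oxy)dihydrofuran-2(3H)-one (all-trans), via lithiated dithiane 15 (not isolated), via lithium enolate 16 (not isolated)
Conditions: n-BuLi, THF, −30 °C; 4, −78 °C; then 14, DMPU, −78 °C → rt
Reagents that add atoms: none
Why: The soft 2-lithio-2-aryl-1,3-dithiane adds to C4 of the butenolide anti to the C5 menthyloxy group (Michael addition), and the enolate is benzylated at C3 anti to the bulky new C4 substituent (tandem Michael addition–alkylation).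

Step 11
Reactants: 17 the TIPS ether
Product: 18 the corresponding benzylic alcohol (CH2OH on ring Y)
Conditions: Bu4NF, AcOH (1:1), THF, 0 °C → rt
Reagents that add atoms: none
Why: Buffered fluoride desilylation frees the benzylic alcohol without epimerising C3 or opening the acetal-lactone.

Step 12
Reactants: 18 the benzylic alcohol
Product: 19 the corresponding benzylic bromide (CH2Br on ring Y)
Conditions: CBr4, PPh3, CH2Cl2, 0 °C; used at once
Reagents that add atoms: carbon tetrabromide BrC(Br)(Br)Br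
Why: The Appel reaction brominates under neutral conditions, so the dithiane, menthyl acetal and benzyl ethers survive.

Step 13
Reactants: 20 4-(benzyloxy)-3-methoxybenzaldehyde
Product: 21 2-[4-(benzyloxy)-3-methoxyphenyl]-1,3-dithiane
Conditions: propane-1,3-dithiol (1.1 equiv), BF3·OEt2 (0.3 equiv), CH2Cl2, 0 °C → rt
Reagents that add atoms: propane-1,3-dithiol SCCCS
Why: Lewis-acid thioacetalisation gives the Michael donor for lactone A.

Step 14
Reactants: 21 2-[4-(benzyloxy)-3-methoxyphenyl]-1,3-dithiane; 4 (5S)-5-(Men-oxy)furan-2(5H)-one; 19 the benzylic bromide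
Product: 24 bis(acetal-lactone) bis(dithiane) with both lactones (3S,4S,5S) all-trans: lactone A carries the 2-aryl-1,3-dithian-2-yl group at C4 and ring Y–CH2 at C3, via lithiated dithiane 22 (not isolated), via lithium enolate 23 (not isolated)
Conditions: 21 (1.5 equiv), n-BuLi, THF, −30 °C; 4 (1.5 equiv), −78 °C; then 19 (1.0 equiv), DMPU, −78 → 0 °C
Reagents that add atoms: none
Why: The same Michael addition (anti to OMen) and enolate benzylation (anti to the C4 dithianyl group) unite the dithiane, the butenolide and the bromide that carries lactone B, setting C3 and C4 of lactone A under auxiliary control.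

Step 15
Reactants: 24 bis(acetal-lactone) bis(dithiane)
Product: 25 bis(acetal-lactone) with both dithiane carbons reduced to CH2
Conditions: NiCl2·6H2O, NaBH4 (Ni2B formed in situ), MeOH/THF, 0 °C → rt
Reagents that add atoms: none
Why: Ni2B desulfurisation cleaves the four benzylic C–S bonds to C–H without touching the aryl benzyl ethers or any stereocentre.

Step 16
Reactants: 25 bis(acetal-lactone)
Product: 28 bis-lactone with both rings (3S,4S)-trans-3,4-dibenzyldihydrofuran-2(3H)-one and four OBn groups, via dialdehyde dicarboxylate 26 (not isolated), via dihydroxy dicarboxylate 27 (not isolated)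
Conditions: NaBH4, KOH, EtOH/H2O/THF, rt; then 2 M HCl, rt
Reagents that add atoms: none
Why: Hydroxide opens each pseudo-ester to a carboxylate and an aldehyde (menthol lost) that NaBH4 reduces at once, and acid closes the γ-lactone onto the new CH2OH (saponification–reduction–lactonisation) with C3 and C4 unchanged.

Step 17
Reactants: 28 bis-lactone
Product: 30 tetra-O-benzyl ether of the target with both lactones (3R,4R)-3-hydroxy, via bis(potassium enolate) 29 (not isolated)
Conditions: KN(SiMe3)2 (2.6 equiv), THF, −78 °C; 2-(phenylsulfonyl)-3-phenyloxaziridine (3 equiv), −78 °C; AcOH quench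
Reagents that add atoms: 2-(phenylsulfonyl)-3-phenyloxaziridine O=S(=O)(c1ccccc1)N1OC1c1ccccc1
Why: In this Davis enolate oxidation the aryl of the C3 benzyl group turns to the face opposite the C4 benzyl group and shields it, so oxygen enters syn to the C4 CH2 and OH replaces H with the benzyl groups staying trans, as is known for trans-dibenzylbutyrolactone enolates.

Step 18
Reactants: 30 tetra-O-benzyl ether
Product: 31 target (CNP0218652.1)
Conditions: H2 (1 atm), 10% Pd/C, EtOAc/MeOH, rt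
Reagents that add atoms: none
Why: Catalytic hydrogenolysis removes the four aryl benzyl ethers, while the lactones, the non-benzylic tertiary alcohols and all four stereocentres are inert.

**Compound list**

1 | furfural | O=Cc1ccco1 | starting material
2 | 5-hydroxyfuran-2(5H)-one (racemic) | O=C1C=CC(O)O1 | intermediate
3 | (+)-menthol, (1S,2R,5S)-5-methyl-2-(propan-2-yl)cyclohexan-1-ol | O[C@H]1C[C@@H](C)CC[C@@H]1C(C)C | starting material
4 | (5S)-5-(Men-oxy)furan-2(5H)-one | O=C1C=C[C@@H](O[C@H]2C[C@@H](C)CC[C@@H]2C(C)C)O1 | intermediate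
5 | 5-bromovanillin (3-bromo-4-hydroxy-5-methoxybenzaldehyde) | COc1cc(C=O)cc(Br)c1O | starting material
6 | 4-(benzyloxy)-3-bromo-5-methoxybenzaldehyde | COc1cc(C=O)cc(Br)c1OCc1ccccc1 | intermediate
7 | 2-[4-(benzyloxy)-3-bromo-5-methoxyphenyl]-1,3-dithiane | COc1cc(C2SCCCS2)cc(Br)c1OCc1ccccc1 | intermediate
8 | [4-(benzyloxy)-3-bromo-5-methoxyphenyl]methanol | COc1cc(CO)cc(Br)c1OCc1ccccc1 | intermediate
9 | {[4-(benzyloxy)-3-bromo-5-methoxyphenyl]methoxy}tri(propan-2-yl)silane | COc1cc(CO[Si](C(C)C)(C(C)C)C(C)C)cc(Br)c1OCc1ccccc1 | intermediate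
10 | [2-(benzyloxy)-3-methoxy-5-(TIPS-oxymethyl)phenyl]lithium | COc1cc(CO[Si](C(C)C)(C(C)C)C(C)C)cc([Li])c1OCc1ccccc1 | intermediate
11 | 2-[2-(benzyloxy)-3-methoxy-5-(TIPS-oxymethyl)phenyl]-4,4,5,5-tetramethyl-1,3,2-dioxaborolane | COc1cc(CO[Si](C(C)C)(C(C)C)C(C)C)cc(B2OC(C)(C)C(C)(C)O2)c1OCc1ccccc1 | intermediate
12 | the biaryl with 1,3-dithian-2-yl at C5 and CH2OTIPS at C5' | COc1cc(C2SCCCS2)cc(c1OCc1ccccc1)-c1cc(CO[Si](C(C)C)(C(C)C)C(C)C)cc(OC)c1OCc1ccccc1 | intermediate
13 | [4-(benzyloxy)-3-methoxyphenyl]methanol | COc1cc(CO)ccc1OCc1ccccc1 | starting material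
14 | 1-(benzyloxy)-4-(bromomethyl)-2-methoxybenzene | COc1cc(CBr)ccc1OCc1ccccc1 | intermediate
15 | 12 lithiated at dithiane C2 | COc1cc(C2([Li])SCCCS2)cc(c1OCc1ccccc1)-c1cc(CO[Si](C(C)C)(C(C)C)C(C)C)cc(OC)c1OCc1ccccc1 | intermediate
16 | lithium enolate of the Michael adduct of 15 and 4 (C4 dithianyl anti to C5 OMen) | [Li]OC1=C[C@H](C2(c3cc(OC)c(OCc4ccccc4)c(c3)-c3cc(CO[Si](C(C)C)(C(C)C)C(C)C)cc(OC)c3OCc3ccccc3)SCCCS2)[C@@H](O[C@H]2C[C@@H](C)CC[C@@H]2C(C)C)O1 | intermediate
17 | (3S,4S,5S)-3-[4-(benzyloxy)-3-methoxybenzyl]-4-{2-[5'-(TIPS-oxymethyl)biaryl-5-yl]-1,3-dithian-2-yl}-5-(Men-oxy)dihydrofuran-2(3H)-one | O=C1O[C@H](O[C@H]2C[C@@H](C)CC[C@@H]2C(C)C)[C@@H](C2(c3cc(OC)c(OCc4ccccc4)c(c3)-c3cc(CO[Si](C(C)C)(C(C)C)C(C)C)cc(OC)c3OCc3ccccc3)SCCCS2)[C@@H]1Cc1ccc(OCc2ccccc2)c(OC)c1 | intermediate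
18 | 17 with CH2OH in place of CH2OTIPS | O=C1O[C@H](O[C@H]2C[C@@H](C)CC[C@@H]2C(C)C)[C@@H](C2(c3cc(OC)c(OCc4ccccc4)c(c3)-c3cc(CO)cc(OC)c3OCc3ccccc3)SCCCS2)[C@@H]1Cc1ccc(OCc2ccccc2)c(OC)c1 | intermediate
19 | 17 with CH2Br in place of CH2OTIPS | O=C1O[C@H](O[C@H]2C[C@@H](C)CC[C@@H]2C(C)C)[C@@H](C2(c3cc(OC)c(OCc4ccccc4)c(c3)-c3cc(CBr)cc(OC)c3OCc3ccccc3)SCCCS2)[C@@H]1Cc1ccc(OCc2ccccc2)c(OC)c1 | intermediate
20 | 4-(benzyloxy)-3-methoxybenzaldehyde (O-benzylvanillin) | COc1cc(C=O)ccc1OCc1ccccc1 | starting material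
21 | 2-[4-(benzyloxy)-3-methoxyphenyl]-1,3-dithiane | COc1cc(C2SCCCS2)ccc1OCc1ccccc1 | intermediate
22 | 21 lithiated at dithiane C2 | COc1cc(C2([Li])SCCCS2)ccc1OCc1ccccc1 | intermediate
23 | lithium enolate of the Michael adduct of 22 and 4 | [Li]OC1=C[C@H](C2(c3ccc(OCc4ccccc4)c(OC)c3)SCCCS2)[C@@H](O[C@H]2C[C@@H](C)CC[C@@H]2C(C)C)O1 | intermediate
24 | bis(acetal-lactone) bis(dithiane), both lactones (3S,4S,5S); ring Y–CH2 on C3 of lactone A, ring X–C(dithiane) on C4 of lactone B | O=C1O[C@H](O[C@H]2C[C@@H](C)CC[C@@H]2C(C)C)[C@@H](C2(c3ccc(OCc4ccccc4)c(OC)c3)SCCCS2)[C@@H]1Cc1cc(OC)c(OCc2ccccc2)c(c1)-c1cc(cc(OC)c1OCc1ccccc1)C1(SCCCS1)[C@@H]1[C@@H](O[C@H]2C[C@@H](C)CC[C@@H]2C(C)C)OC(=O)[C@H]1Cc1ccc(OCc2ccccc2)c(OC)c1 | intermediate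
25 | bis(acetal-lactone), both lactones (3S,4S,5S)-3,4-dibenzyl-5-(Men-oxy) | O=C1O[C@H](O[C@H]2C[C@@H](C)CC[C@@H]2C(C)C)[C@@H](Cc2ccc(OCc3ccccc3)c(OC)c2)[C@@H]1Cc1cc(OC)c(OCc2ccccc2)c(c1)-c1cc(cc(OC)c1OCc1ccccc1)C[C@@H]1[C@@H](O[C@H]2C[C@@H](C)CC[C@@H]2C(C)C)OC(=O)[C@H]1Cc1ccc(OCc2ccccc2)c(OC)c1 | intermediate
26 | ring-opened dialdehyde dicarboxylate, dipotassium salt | [K+].[K+].[O-]C(=O)[C@@H](Cc1cc(OC)c(OCc2ccccc2)c(c1)-c1cc(cc(OC)c1OCc1ccccc1)C[C@H](C=O)[C@H](Cc1ccc(OCc2ccccc2)c(OC)c1)C([O-])=O)[C@H](Cc1ccc(OCc2ccccc2)c(OC)c1)C=O | intermediate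
27 | ring-opened dihydroxy dicarboxylate, dipotassium salt | [K+].[K+].[O-]C(=O)[C@@H](Cc1cc(OC)c(OCc2ccccc2)c(c1)-c1cc(cc(OC)c1OCc1ccccc1)C[C@H](CO)[C@H](Cc1ccc(OCc2ccccc2)c(OC)c1)C([O-])=O)[C@H](Cc1ccc(OCc2ccccc2)c(OC)c1)CO | intermediate
28 | bis-lactone, both rings (3S,4S)-trans-3,4-dibenzyldihydrofuran-2(3H)-one, four OBn | O=C1OC[C@@H](Cc2ccc(OCc3ccccc3)c(OC)c2)[C@@H]1Cc1cc(OC)c(OCc2ccccc2)c(c1)-c1cc(cc(OC)c1OCc1ccccc1)C[C@@H]1COC(=O)[C@H]1Cc1ccc(OCc2ccccc2)c(OC)c1 | intermediate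
29 | bis(potassium enolate) of 28 | [K]OC1=C(Cc2cc(OC)c(OCc3ccccc3)c(c2)-c2cc(cc(OC)c2OCc2ccccc2)C[C@@H]2COC(O[K])=C2Cc2ccc(OCc3ccccc3)c(OC)c2)[C@H](Cc2ccc(OCc3ccccc3)c(OC)c2)CO1 | intermediate
30 | tetra-O-benzyl target, both lactones (3R,4R)-3-hydroxy with trans benzyl groups | O=C1OC[C@@H](Cc2ccc(OCc3ccccc3)c(OC)c2)[C@]1(O)Cc1cc(OC)c(OCc2ccccc2)c(c1)-c1cc(cc(OC)c1OCc1ccccc1)C[C@@H]1COC(=O)[C@@]1(O)Cc1ccc(OCc2ccccc2)c(OC)c1 | intermediate
31 | target: two (3R,4R)-3-hydroxy-3,4-bis(4-hydroxy-3-methoxybenzyl)dihydrofuran-2(3H)-one units joined by a biaryl bond between C5 of the C3-benzyl ring of lactone A and C5 of the C4-benzyl ring of lactone B | COc1cc(C[C@@H]2COC(=O)[C@@]2(O)Cc2cc(OC)c(O)c(-c3cc(C[C@@H]4COC(=O)[C@@]4(O)Cc4ccc(O)c(OC)c4)cc(OC)c3O)c2)ccc1O | target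

**Totals**

Total step count: 18. Longest linear sequence: 13 steps (5 → 6 → 8 → 9 → 11 → 12 → 17 → 18 → 19 → 24 → 25 → 28 → 30 → 31).

**Three steps most likely to fail**

Step 8 (Suzuki coupling with a thioacetal on board and two ortho-alkoxy partners). If sulfur slows the catalyst, the fallback sets out from 6 and 11. Aldehyde 6 is coupled with boronate 11 under the same Pd(OAc)2/SPhos/K3PO4 system to give the biaryl aldehyde F1. F1 is then thioacetalised with propane-1,3-dithiol under a mild catalyst (I2 or MgBr2·OEt2, CH2Cl2, rt) that spares the TIPS ether, and the route is rejoined at 12.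

Step 14 (three-component union with the valuable bromide 19). If the one-pot trapping is incomplete or enolate/proton exchange interferes, the fallback sets out from 21 and 4. The lithiated dithiane is added to 4 and the enolate is protonated at −78 °C (NH4Cl) to give the isolable Michael adduct lactone F2. Purified F2 is re-enolised with LiN(iPr)2 in THF/DMPU at −78 °C and alkylated with 19, again anti to the C4 dithianyl group, and the route is rejoined at 24.

Step 17 (double enolate hydroxylation; conversion, sulfonimine side reactions and facial selectivity at two centres). The fallback sets out from 28. Bis-enolisation with KN(SiMe3)2 and O-silylation with Me3SiCl give the bis(trimethylsilyl ketene acetal) F3. F3 is oxidised as a neutral species with m-CPBA (NaHCO3, hexane/CH2Cl2, −20 °C, Rubottom oxidation) and desilylated with Bu4NF/AcOH, and the route is rejoined at 30.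

**Further compounds**

F1 | step 8 | 2,2'-bis(benzyloxy)-3,3'-dimethoxy-5'-(TIPS-oxymethyl)biphenyl-5-carbaldehyde | COc1cc(C=O)cc(c1OCc1ccccc1)-c1cc(CO[Si](C(C)C)(C(C)C)C(C)C)cc(OC)c1OCc1ccccc1
F2 | step 14 | (4S,5S)-4-{2-[4-(benzyloxy)-3-methoxyphenyl]-1,3-dithian-2-yl}-5-(Men-oxy)dihydrofuran-2(3H)-one | O=C1C[C@H](C2(c3ccc(OCc4ccccc4)c(OC)c3)SCCCS2)[C@@H](O[C@H]2C[C@@H](C)CC[C@@H]2C(C)C)O1
F3 | step 17 | bis(trimethylsilyl ketene acetal) of bis-lactone 28 | C[Si](C)(C)OC1=C(Cc2cc(OC)c(OCc3ccccc3)c(c2)-c2cc(cc(OC)c2OCc2ccccc2)C[C@@H]2COC(O[Si](C)(C)C)=C2Cc2ccc(OCc3ccccc3)c(OC)c2)[C@H](Cc2ccc(OCc3ccccc3)c(OC)c2)CO1
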